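**Retrosynthetic overview**
- Stypandrol comes from its tetra-O-methyl ether by a final global O-demethylation.
- The 7,7′-biaryl bond comes from a Suzuki–Miyaura union of a 7-bromonaphthalene with the pinacol boronate made from that same bromide.
- Each naphthalene comes from the key fragment union: intermolecular Michael addition of a laterally lithiated o-toluate to (E)-4-methoxypent-3-en-2-one, then Dieckmann (Claisen) closure and loss of MeOH.
- The toluate comes from 2-bromo-5-methylphenol (ortho-formylation, O-methylation, oxidation, esterification); the enone comes from acetylacetone and trimethyl orthoformate.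
- Ring order: benzene ring bought, then the acetyl/methyl-bearing ring by annulation, then the two naphthalenes joined, then deprotection.

Assumption: the SMILES has no stereodescriptors and the 7,7′-axis carries only one ortho substituent (OH) per ring, so it rotates freely; the target is treated as achiral and no stereocontrol is needed.

**Route**

Step 1
Reactants: 1 2-bromo-5-methylphenol
Product: 3 3-bromo-2-hydroxy-6-methylbenzaldehyde, via hydroxymethylphenol magnesium salt 2 (not isolated)
Conditions: MgCl2 (2 equiv), Et3N (4 equiv), (CH2O)n (6 equiv), MeCN, reflux; then 1 M HCl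
Reagents that add atoms: paraformaldehyde (as formaldehyde) C=O
Why: Magnesium-mediated (Casnati–Skattebøl) ortho-formylation delivers formaldehyde only ortho to the phenoxide oxygen, the other ortho site is blocked by Br, and the salicyl alkoxide is oxidised in situ by hydride transfer to a second formaldehyde.

Step 2
Reactants: 3 3-bromo-2-hydroxy-6-methylbenzaldehyde
Product: 4 3-bromo-2-methoxy-6-methylbenzaldehyde
Conditions: MeI, K2CO3, DMF, rt
Reagents that add atoms: iodomethane CI
Why: Williamson O-methylation of the acidic salicylaldehyde phenol is straightforward and masks the phenol before oxidation and carbanion chemistry.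

Step 3
Reactants: 4 3-bromo-2-methoxy-6-methylbenzaldehyde
Product: 5 3-bromo-2-methoxy-6-methylbenzoic acid
Conditions: NaClO2, NaH2PO4, 2-methylbut-2-ene, t-BuOH/H2O, rt
Reagents that add atoms: sodium chlorite [Na+].[O-]Cl=O
Why: Pinnick oxidation converts even hindered aryl aldehydes cleanly to acids, and the alkene scavenger removes HOCl before it can chlorinate the anisole ring.

Step 4
Reactants: 5 3-bromo-2-methoxy-6-methylbenzoic acid
Product: 6 methyl 3-bromo-2-methoxy-6-methylbenzoate
Conditions: MeI, K2CO3, DMF, rt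
Reagents that add atoms: iodomethane CI
Why: SN2 O-alkylation of the carboxylate avoids the slow tetrahedral-intermediate pathway of Fischer esterification on a 2,6-disubstituted benzoic acid.

Step 5
Reactants: 7 pentane-2,4-dione (acetylacetone)
Product: 9 (E)-4-methoxypent-3-en-2-one, via 4,4-dimethoxypentan-2-one 8 (not isolated)
Conditions: HC(OMe)3, TsOH·H2O (cat.), MeOH, 55 °C; distil
Reagents that add atoms: trimethyl orthoformate COC(OC)OC
Why: Acid-catalysed ketalisation by the orthoester followed by loss of methanol gives the conjugated (thermodynamic E) β-methoxy enone, a vinylogous ester.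

Step 6
Reactants: 6 methyl 3-bromo-2-methoxy-6-methylbenzoate; 9 (E)-4-methoxypent-3-en-2-one
Product: 13 1-(7-bromo-1-hydroxy-8-methoxy-3-methylnaphthalen-2-yl)ethan-1-one, via benzylic organolithium 10 (not isolated), via Michael adduct enolate 11 (not isolated), via Dieckmann tetralone 12 (not isolated)
Conditions: LDA (1.2 equiv), THF, −78 °C (6 added to LDA), 20 min; then 9 (1.3 equiv), −78 °C → rt; then 1 M HCl
Reagents that add atoms: none
Why: Staunton–Weinreb annulation, in which the lithiated o-toluate adds intermolecularly in Michael fashion to the β-carbon of the vinylogous ester, the resulting ketone enolate closes onto the ester (Dieckmann/Claisen) and β-elimination of methanol aromatises the new ring, so the transient stereocentres are destroyed.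

Step 7
Reactants: 13 1-(7-bromo-1-hydroxy-8-methoxy-3-methylnaphthalen-2-yl)ethan-1-one
Product: 14 1-(7-bromo-1,8-dimethoxy-3-methylnaphthalen-2-yl)ethan-1-one
Conditions: MeI, Cs2CO3, DMF, 40 °C
Reagents that add atoms: iodomethane CI
Why: Williamson methylation with the caesium naphtholate overcomes the chelation of the 1-OH to the acetyl group and removes an electron-rich naphtholate that would slow oxidative addition and promote protodeboronation in the coupling steps.

Step 8
Reactants: 14 1-(7-bromo-1,8-dimethoxy-3-methylnaphthalen-2-yl)ethan-1-one (half of the material)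
Product: 15 1-[1,8-dimethoxy-3-methyl-7-(4,4,5,5-tetramethyl-1,3,2-dioxaborolan-2-yl)naphthalen-2-yl]ethan-1-one
Conditions: B2pin2 (1.2 equiv), Pd(dppf)Cl2 (5 mol %), KOAc, 1,4-dioxane, 90 °C
Reagents that add atoms: bis(pinacolato)diboron CC1(C)OB(OC1(C)C)B1OC(C)(C)C(C)(C)O1
Why: Miyaura borylation tolerates the aryl ketone and ethers, and the weak base KOAc prevents premature homocoupling.

Step 9
Reactants: 14 1-(7-bromo-1,8-dimethoxy-3-methylnaphthalen-2-yl)ethan-1-one; 15 1-[1,8-dimethoxy-3-methyl-7-(4,4,5,5-tetramethyl-1,3,2-dioxaborolan-2-yl)naphthalen-2-yl]ethan-1-one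
Product: 16 1,1'-(1,1',8,8'-tetramethoxy-6,6'-dimethyl-[2,2'-binaphthalene]-7,7'-diyl)di(ethan-1-one)
Conditions: Pd(OAc)2 (5 mol %), SPhos (10 mol %), K3PO4, toluene/H2O 10:1, 90 °C
Reagents that add atoms: none
Why: Suzuki–Miyaura coupling forms a biaryl with only one ortho substituent per ring easily, and it fixes the 7,7′-regiochemistry through the positions of Br and B, with no stereogenic axis to control.

Step 10
Reactants: 16 1,1'-(1,1',8,8'-tetramethoxy-6,6'-dimethyl-[2,2'-binaphthalene]-7,7'-diyl)di(ethan-1-one)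
Product: 18 stypandrol, via cyclic bromoboronate 17 (not isolated)
Conditions: BBr3 (8 equiv), CH2Cl2, −78 °C → rt, Ar; then degassed H2O, 0 °C
Reagents that add atoms: none
Why: BBr3 Lewis-acid ether cleavage is assisted by chelation to the acetyl carbonyl and by formation of a cyclic peri-borate, which hydrolyses on work-up to the tetrol (air is excluded because the product is oxidation-prone).

**Compound list**

1 | 2-bromo-5-methylphenol | Cc1ccc(Br)c(O)c1 | starting material
2 | 6-bromo-2-(hydroxymethyl)-3-methylphenol (present as its magnesium salt) | Cc1ccc(Br)c(O)c1CO | intermediate (not isolated)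
3 | 3-bromo-2-hydroxy-6-methylbenzaldehyde | Cc1ccc(Br)c(O)c1C=O | intermediate
4 | 3-bromo-2-methoxy-6-methylbenzaldehyde | COc1c(Br)ccc(C)c1C=O | intermediate
5 | 3-bromo-2-methoxy-6-methylbenzoic acid | COc1c(Br)ccc(C)c1C(=O)O | intermediate
6 | methyl 3-bromo-2-methoxy-6-methylbenzoate | COC(=O)c1c(C)ccc(Br)c1OC | intermediate
7 | pentane-2,4-dione | CC(=O)CC(C)=O | starting material
8 | 4,4-dimethoxypentan-2-one | CC(=O)CC(C)(OC)OC | intermediate (not isolated)
9 | (E)-4-methoxypent-3-en-2-one | CO/C(C)=C/C(C)=O | intermediate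
10 | methyl 3-bromo-6-(lithiomethyl)-2-methoxybenzoate | [Li]Cc1ccc(Br)c(OC)c1C(=O)OC | intermediate (not isolated)
11 | lithium enolate of methyl 3-bromo-2-methoxy-6-(2-methoxy-2-methyl-4-oxopentyl)benzoate (racemic) | COC(=O)c1c(OC)c(Br)ccc1CC(C)(OC)C=C(C)O[Li] | intermediate (not isolated)
12 | 2-acetyl-7-bromo-3,8-dimethoxy-3-methyl-3,4-dihydronaphthalen-1(2H)-one (racemic diastereomer mixture, present as its lithium enolate) | CC(=O)C1C(=O)c2c(OC)c(Br)ccc2CC1(C)OC | intermediate (not isolated)
13 | 1-(7-bromo-1-hydroxy-8-methoxy-3-methylnaphthalen-2-yl)ethan-1-one | CC(=O)c1c(C)cc2ccc(Br)c(OC)c2c1O | intermediate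
14 | 1-(7-bromo-1,8-dimethoxy-3-methylnaphthalen-2-yl)ethan-1-one | CC(=O)c1c(C)cc2ccc(Br)c(OC)c2c1OC | intermediate
15 | 1-[1,8-dimethoxy-3-methyl-7-(4,4,5,5-tetramethyl-1,3,2-dioxaborolan-2-yl)naphthalen-2-yl]ethan-1-one | CC(=O)c1c(C)cc2ccc(B3OC(C)(C)C(C)(C)O3)c(OC)c2c1OC | intermediate
16 | 1,1'-(1,1',8,8'-tetramethoxy-6,6'-dimethyl-[2,2'-binaphthalene]-7,7'-diyl)di(ethan-1-one) | CC(=O)c1c(C)cc2ccc(-c3ccc4cc(C)c(C(C)=O)c(OC)c4c3OC)c(OC)c2c1OC | intermediate
17 | bis(cyclic peri-bromoboronate) of stypandrol | CC(=O)c1c(C)cc2ccc(-c4ccc5cc(C)c(C(C)=O)c6OB(Br)Oc4c56)c3OB(Br)Oc1c23 | intermediate (not isolated)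
18 | stypandrol, 1,1'-(1,1',8,8'-tetrahydroxy-6,6'-dimethyl-[2,2'-binaphthalene]-7,7'-diyl)di(ethan-1-one) | CC(=O)c1c(C)cc2ccc(-c3ccc4cc(C)c(C(C)=O)c(O)c4c3O)c(O)c2c1O | target

**Summary**

Total step count: 10.
Longest linear sequence: 9 steps (1 → 3 → 4 → 5 → 6 → 13 → 14 → 15 → 16 → 18); step 5 is a one-step side branch.

Steps most likely to fail:

Step 1 (formylation at an ortho carbon flanked by a methyl group, on a bromine-deactivated phenol). The fallback sets out from 1 and comes back at 4, and installs the carbon by sigmatropic rearrangement instead of electrophilic substitution. Allyl bromide/K2CO3 in acetone gives 1-bromo-4-methyl-2-(prop-2-en-1-yloxy)benzene F1. Aromatic Claisen rearrangement (N,N-diethylaniline, 190 °C) delivers the allyl group mainly to the one free ortho carbon and gives 6-bromo-3-methyl-2-(prop-2-en-1-yl)phenol F2. MeI/K2CO3 gives 1-bromo-2-methoxy-4-methyl-3-(prop-2-en-1-yl)benzene F3. Isomerisation with RuHCl(CO)(PPh3)3 (cat.) in toluene at 80 °C gives 1-bromo-2-methoxy-4-methyl-3-[(E)-prop-1-en-1-yl]benzene F4. Ozonolysis (O3, CH2Cl2/MeOH, −78 °C; Me2S) gives aldehyde 4.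

Step 6 (the toluate anion may deprotonate the methyl ketone or add 1,2 instead of adding in Michael fashion). The fallback sets out from 6 and comes back at 13, and separates the two bond formations into a Claisen acylation and an aldol condensation. Anion 10 (LDA 2.2 equiv, THF, −78 °C) is acylated with N-methoxy-N-methylacetamide to methyl 3-bromo-2-methoxy-6-(2-oxopropyl)benzoate F5. TsOH in refluxing toluene closes the enol lactone 7-bromo-8-methoxy-3-methyl-1H-isochromen-1-one F6. The lithium enolate of acetone (LDA, acetone, THF, −78 → 0 °C) opens this activated lactone by Claisen acylation to 1-[3-bromo-2-methoxy-6-(2-oxopropyl)phenyl]butane-1,3-dione F7. K2CO3/MeOH (or warm AcOH) then effects intramolecular aldol condensation and dehydration to naphthol 13.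

Step 10 (fourfold demethylation on an oxidation-sensitive binaphthol). The fallback sets out from 13 and comes back at 18, and moves the methyl ether cleavage to the monomer so the last step is mild acid. BBr3 (CH2Cl2, −78 → 0 °C) on 13 cleaves the single peri-methoxy group to 1-(7-bromo-1,8-dihydroxy-3-methylnaphthalen-2-yl)ethan-1-one F8. MOMCl/NaH (2.2 equiv) in DMF at 0 °C gives 1-[7-bromo-1,8-bis(methoxymethoxy)-3-methylnaphthalen-2-yl]ethan-1-one F9. Miyaura borylation of half of F9 (B2pin2, Pd(dppf)Cl2, KOAc, dioxane, 90 °C) gives 1-[1,8-bis(methoxymethoxy)-3-methyl-7-(4,4,5,5-tetramethyl-1,3,2-dioxaborolan-2-yl)naphthalen-2-yl]ethan-1-one F10. Suzuki coupling of F9 with F10 (Pd(OAc)2/SPhos, K3PO4, toluene/H2O, 90 °C) gives 1,1'-[1,1',8,8'-tetrakis(methoxymethoxy)-6,6'-dimethyl-[2,2'-binaphthalene]-7,7'-diyl]di(ethan-1-one) F11. HCl in MeOH/THF at 40 °C under argon then releases 18.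

**Further compounds**

F1 | step 1 | 1-bromo-4-methyl-2-(prop-2-en-1-yloxy)benzene | C=CCOc1cc(C)ccc1Br
F2 | step 1 | 6-bromo-3-methyl-2-(prop-2-en-1-yl)phenol | C=CCc1c(C)ccc(Br)c1O
F3 | step 1 | 1-bromo-2-methoxy-4-methyl-3-(prop-2-en-1-yl)benzene | C=CCc1c(C)ccc(Br)c1OC
F4 | step 1 | 1-bromo-2-methoxy-4-methyl-3-[(E)-prop-1-en-1-yl]benzene | C/C=C/c1c(C)ccc(Br)c1OC
F5 | step 6 | methyl 3-bromo-2-methoxy-6-(2-oxopropyl)benzoate | COC(=O)c1c(OC)c(Br)ccc1CC(C)=O
F6 | step 6 | 7-bromo-8-methoxy-3-methyl-1H-isochromen-1-one | CC1=Cc2ccc(Br)c(OC)c2C(=O)O1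
F7 | step 6 | 1-[3-bromo-2-methoxy-6-(2-oxopropyl)phenyl]butane-1,3-dione | CC(=O)CC(=O)c1c(OC)c(Br)ccc1CC(C)=O
F8 | step 10 | 1-(7-bromo-1,8-dihydroxy-3-methylnaphthalen-2-yl)ethan-1-one | CC(=O)c1c(C)cc2ccc(Br)c(O)c2c1O
F9 | step 10 | 1-[7-bromo-1,8-bis(methoxymethoxy)-3-methylnaphthalen-2-yl]ethan-1-one | CC(=O)c1c(C)cc2ccc(Br)c(OCOC)c2c1OCOC
F10 | step 10 | 1-[1,8-bis(methoxymethoxy)-3-methyl-7-(4,4,5,5-tetramethyl-1,3,2-dioxaborolan-2-yl)naphthalen-2-yl]ethan-1-one | CC(=O)c1c(C)cc2ccc(B3OC(C)(C)C(C)(C)O3)c(OCOC)c2c1OCOC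
F11 | step 10 | 1,1'-[1,1',8,8'-tetrakis(methoxymethoxy)-6,6'-dimethyl-[2,2'-binaphthalene]-7,7'-diyl]di(ethan-1-one) | CC(=O)c1c(C)cc2ccc(-c3ccc4cc(C)c(C(C)=O)c(OCOC)c4c3OCOC)c(OCOC)c2c1OCOC
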